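**Plan**

- Retrosynthesis: both C–O bonds of the tetrahydrofuran are cut first (back to the C2-symmetric 1,4-diol and its diacyl oxidation level), then the two aryl–CH2 bonds, then the central C3–C4 bond between two propionyl units.
- Enabling feature: each benzylic CH2 hangs on ring carbon C3 or C4 and is therefore β to ring carbon C2 or C5. When C2 and C5 are N-(quinolin-8-yl)carboxamide carbons, each benzylic carbon is a β-methyl group within reach of a five-membered palladacycle.
- Forward order: C3–C4 by oxidative enolate homocoupling of a propionyl oxazolidinone; exchange of the auxiliary for two 8-aminoquinoline amides; twofold methyl C–H arylation with 4-iodoveratrole; reductive removal of both amides; the only ring (the tetrahydrofuran) closes last by cyclodehydration.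
- Stereochemistry: both centres are set as S,S in step 1 by the (R)-4-benzyl auxiliary. No later step makes or breaks a bond at these carbons, and the substituent priorities keep the same order, so the descriptors stay S,S from 3 to 17.

Key step: step 4

Assumption: compound 1 is purchased as such; the target is the trans (3S,4S) isomer, which corresponds to the (2S,3S) series of all open-chain intermediates.

**Step 1**
Reactants: 1 (R)-4-benzyl-3-propionyloxazolidin-2-one (2 equiv)
Product: 3 (2S,3S)-1,4-bis[(R)-4-benzyl-2-oxooxazolidin-3-yl]-2,3-dimethylbutane-1,4-dione, via lithium Z-enolate 2 (not isolated)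
Conditions: LiN(iPr)2 (LDA), THF, −78 °C; then TiCl4, −78 °C → rt
Reagents that add atoms: none
Why: Oxidative enolate homocoupling, in which the chelated Z-enolate 2 is oxidised by TiCl4 (tetravalent titanium going to trivalent titanium) and the C–C bond forms on the enolate face away from the benzyl group of each (R)-auxiliary, the same facial sense as in alkylations of this enolate, which should set both new centres as S.

**Step 2**
Reactants: 3 (2S,3S)-1,4-bis[(R)-4-benzyl-2-oxooxazolidin-3-yl]-2,3-dimethylbutane-1,4-dione
Product: 5 (2S,3S)-2,3-dimethylsuccinic acid, via diperoxy acid 4 (not isolated)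
Conditions: LiOH·H2O, 30% aq H2O2, THF/H2O, 0 °C; then aq Na2SO3; then HCl to pH 2
Reagents that add atoms: hydrogen peroxide, OO (acting as lithium hydroperoxide)
Why: Hydroperoxide cleavage of an N-acyl oxazolidinone, in which the small hydroperoxide anion attacks the exocyclic carbonyl, the peracid 4 is reduced by sulfite, and the weakly basic medium at 0 °C should leave the α-centres untouched while the auxiliary is recovered.

**Step 3**
Reactants: 5 (2S,3S)-2,3-dimethylsuccinic acid; 6 8-aminoquinoline (2.5 equiv)
Product: 9 (2S,3S)-2,3-dimethyl-N1,N4-di(quinolin-8-yl)succinamide, via trans-anhydride 7 (not isolated), via amide acid 8 (not isolated)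
Conditions: DIC (2.4 equiv), HOAt, CH2Cl2/DMF, 0 → 40 °C
Reagents that add atoms: none
Why: Carbodiimide amide coupling by the active-ester method, in which DIC first dehydrates the diacid to anhydride 7, 8-aminoquinoline opens it to amide acid 8, and a second activation as the OAt ester acylates the excess amine, all without added base so that the α-centres are not enolised.

**Step 4**
Reactants: 9 (2S,3S)-2,3-dimethyl-N1,N4-di(quinolin-8-yl)succinamide; 10 4-iodo-1,2-dimethoxybenzene (3 equiv)
Product: 12 (2S,3S)-2,3-bis(3,4-dimethoxybenzyl)-N1,N4-di(quinolin-8-yl)succinamide, via monoarylated diamide 11 (not isolated)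
Conditions: Pd(OAc)2 (20 mol %), AgOAc (3 equiv), (BnO)2PO2H (40 mol %), t-AmylOH, 90 °C, argon
Reagents that add atoms: none
Why: Each deprotonated N-(quinolin-8-yl)amide binds divalent palladium through the amide and quinoline nitrogens, acetate-assisted concerted metalation-deprotonation of the methyl group on the adjacent α-carbon gives a five-membered palladacycle, oxidative addition of 10 raises the metal to tetravalent palladium, and C–C reductive elimination forms the aryl–CH2 bond while AgOAc takes up iodide and returns the palladium carboxylate; the cycle runs first on one arm (to 11) and then on the other. The closest known reaction type is the 8-aminoquinoline-directed, Pd(OAc)2-catalysed β-methyl C–H arylation of α-substituted propanamides with aryl iodides and a silver carboxylate, used here on both halves of a C2-symmetric diamide. No ring closes and no stereocentre is formed: the two S centres lie α to the amides, take no part in the catalytic cycle and should survive the weakly basic acetate medium. The selectivity needed is for the two methyl groups over the tertiary C–H of the neighbouring methine and over the newly formed benzylic CH2; the palladacycle geometry confines reaction to β-carbons, primary C–H bonds are cleaved faster than the tertiary or the more crowded secondary ones, and the aryl iodide is held near three equivalents so that a third arylation finds little reagent. A hindered alcohol solvent, the phosphate additive and 90 °C rather than higher temperatures are chosen to limit binding of one palladium by both arms and thermal closure to the N-quinolinyl succinimide.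

**Step 5**
Reactants: 12 (2S,3S)-2,3-bis(3,4-dimethoxybenzyl)-N1,N4-di(quinolin-8-yl)succinamide
Product: 13 (2S,3S)-N1,N4-bis(tert-butoxycarbonyl)-2,3-bis(3,4-dimethoxybenzyl)-N1,N4-di(quinolin-8-yl)succinamide
Conditions: Boc2O (8 equiv), DMAP (2 equiv), MeCN, 50 °C
Reagents that add atoms: di-tert-butyl dicarbonate (Boc2O), CC(C)(C)OC(=O)OC(=O)OC(C)(C)C
Why: DMAP-catalysed N-acylation of a secondary anilide with Boc2O (N-Boc amide activation), which twists each amide out of conjugation and makes its acyl group about as electrophilic as an imide, the usual way of loosening N-(quinolin-8-yl)amides.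

**Step 6**
Reactants: 13 (2S,3S)-N1,N4-bis(tert-butoxycarbonyl)-2,3-bis(3,4-dimethoxybenzyl)-N1,N4-di(quinolin-8-yl)succinamide
Product: 15 (2S,3S)-2,3-bis(3,4-dimethoxybenzyl)butane-1,4-diol, via lactone 14 (not isolated)
Conditions: LiBH4 (6 equiv), THF, 0 °C → rt; then aq NH4Cl
Reagents that add atoms: none
Why: Borohydride reductive cleavage of N-acyl carbamates, in which hydride adds to the twisted amide carbonyl rather than the Boc carbonyl, the carbamate anion is expelled and the aldehyde is reduced on; the first alkoxide is expected to close onto the second acyl carbamate to give lactone 14, which LiBH4 also reduces, so either path should end at the diol without touching the stereocentres.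

**Step 7**
Reactants: 15 (2S,3S)-2,3-bis(3,4-dimethoxybenzyl)butane-1,4-diol
Product: 17 (3S,4S)-3,4-bis(3,4-dimethoxybenzyl)tetrahydrofuran, via monotosylate 16 (not isolated)
Conditions: TsCl (1.1 equiv), pyridine, 0 °C → rt, then 60 °C
Reagents that add atoms: none
Why: Cyclodehydration of a 1,4-diol by monosulfonylation and intramolecular Williamson etherification, in which the free hydroxyl of 16 displaces the primary tosylate in a 5-exo-tet closure, so the two stereocentres, which are not reaction sites, keep their configuration.

**Compound list**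

1 | (R)-4-benzyl-3-propionyloxazolidin-2-one | CCC(=O)N1[C@H](Cc2ccccc2)COC1=O | starting material
2 | lithium (Z)-1-[(R)-4-benzyl-2-oxooxazolidin-3-yl]prop-1-en-1-olate (formed in the flask) | C/C=C(\O[Li])N1[C@H](Cc2ccccc2)COC1=O | intermediate
3 | (2S,3S)-1,4-bis[(R)-4-benzyl-2-oxooxazolidin-3-yl]-2,3-dimethylbutane-1,4-dione | O=C([C@@H](C)[C@H](C)C(=O)N1[C@H](Cc2ccccc2)COC1=O)N1[C@H](Cc2ccccc2)COC1=O | intermediate
4 | (2S,3S)-2,3-dimethylbutanediperoxoic acid (formed in the flask, present as its lithium salt) | OOC(=O)[C@@H](C)[C@H](C)C(=O)OO | intermediate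
5 | (2S,3S)-2,3-dimethylsuccinic acid | OC(=O)[C@@H](C)[C@H](C)C(=O)O | intermediate
6 | 8-aminoquinoline | Nc1cccc2cccnc12 | starting material
7 | (3S,4S)-3,4-dimethyldihydrofuran-2,5-dione (trans-anhydride, formed in the flask) | O=C1[C@@H](C)[C@H](C)C(=O)O1 | intermediate
8 | (2S,3S)-2,3-dimethyl-4-oxo-4-(quinolin-8-ylamino)butanoic acid (formed in the flask) | OC(=O)[C@@H](C)[C@H](C)C(=O)Nc1cccc2cccnc12 | intermediate
9 | (2S,3S)-2,3-dimethyl-N1,N4-di(quinolin-8-yl)succinamide | O=C(Nc1cccc2cccnc12)[C@@H](C)[C@H](C)C(=O)Nc1cccc2cccnc12 | intermediate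
10 | 4-iodo-1,2-dimethoxybenzene | COc1ccc(I)cc1OC | starting material
11 | (2S,3S)-2-(3,4-dimethoxybenzyl)-3-methyl-N1,N4-di(quinolin-8-yl)succinamide (formed in the flask) | O=C(Nc1cccc2cccnc12)[C@@H](Cc1ccc(OC)c(OC)c1)[C@H](C)C(=O)Nc1cccc2cccnc12 | intermediate
12 | (2S,3S)-2,3-bis(3,4-dimethoxybenzyl)-N1,N4-di(quinolin-8-yl)succinamide | O=C(Nc1cccc2cccnc12)[C@@H](Cc1ccc(OC)c(OC)c1)[C@H](Cc1ccc(OC)c(OC)c1)C(=O)Nc1cccc2cccnc12 | intermediate
13 | (2S,3S)-N1,N4-bis(tert-butoxycarbonyl)-2,3-bis(3,4-dimethoxybenzyl)-N1,N4-di(quinolin-8-yl)succinamide | O=C([C@@H](Cc1ccc(OC)c(OC)c1)[C@H](Cc1ccc(OC)c(OC)c1)C(=O)N(C(=O)OC(C)(C)C)c1cccc2cccnc12)N(C(=O)OC(C)(C)C)c1cccc2cccnc12 | intermediate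
14 | (3S,4S)-3,4-bis(3,4-dimethoxybenzyl)dihydrofuran-2(3H)-one (formed in the flask) | O1C[C@@H](Cc2ccc(OC)c(OC)c2)[C@H](Cc2ccc(OC)c(OC)c2)C1=O | intermediate
15 | (2S,3S)-2,3-bis(3,4-dimethoxybenzyl)butane-1,4-diol | OC[C@@H](Cc1ccc(OC)c(OC)c1)[C@H](Cc1ccc(OC)c(OC)c1)CO | intermediate
16 | (2S,3S)-2,3-bis(3,4-dimethoxybenzyl)-4-hydroxybutyl 4-methylbenzenesulfonate (formed in the flask) | Cc1ccc(cc1)S(=O)(=O)OC[C@@H](Cc1ccc(OC)c(OC)c1)[C@H](Cc1ccc(OC)c(OC)c1)CO | intermediate
17 | (3S,4S)-3,4-bis(3,4-dimethoxybenzyl)tetrahydrofuran | COc1ccc(C[C@@H]2COC[C@H]2Cc2ccc(OC)c(OC)c2)cc1OC | target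

**Step count and risks**

Total step count: 7. Longest linear sequence: 7 steps (1 → 17).

Steps most likely to fail:

1. Step 4 (twofold C–H arylation). The diamide may bind one palladium through both chelating arms so that turnover stalls; the new benzylic CH2 may be arylated again; or one amide nitrogen may close onto the other acyl group with loss of 8-aminoquinoline. The fallback sets out from 10 and returns at 15, and brings in the aryl–CH2 carbons as part of the acyl unit before the central bond is made. The (R)-4-benzyloxazolidin-2-one recovered in step 2 is N-acylated with acryloyl chloride (Et3N, LiCl, THF) to (R)-3-acryloyl-4-benzyloxazolidin-2-one F1. A Heck reaction of 10 with it (Pd(OAc)2, P(o-tol)3, Et3N, MeCN, 80 °C) should give (R,E)-4-benzyl-3-[3-(3,4-dimethoxyphenyl)acryloyl]oxazolidin-2-one F2. Hydrogenation over Pd on carbon in EtOAc saturates the alkene to (R)-4-benzyl-3-[3-(3,4-dimethoxyphenyl)propanoyl]oxazolidin-2-one F3. Deprotonation with LiN(iPr)2 at −78 °C gives lithium (Z)-1-[(R)-4-benzyl-2-oxooxazolidin-3-yl]-3-(3,4-dimethoxyphenyl)prop-1-en-1-olate F4, which TiCl4 couples oxidatively as in step 1 to (2S,3S)-1,4-bis[(R)-4-benzyl-2-oxooxazolidin-3-yl]-2,3-bis(3,4-dimethoxybenzyl)butane-1,4-dione F5. LiBH4 in THF then removes both auxiliaries reductively and should deliver diol 15, from which step 7 runs unchanged.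

2. Step 3 (bis-amide formation). Once the first amide is in place, the re-activated amide acid may close on itself faster than the weakly nucleophilic 8-aminoquinoline attacks, which would drain material into the cyclic imide. The fallback sets out from 5 and returns at 9, and uses the ring closure instead of fighting it. DCC (1 equiv, CH2Cl2, 0 °C) converts 5 to anhydride 7, now isolated, and 6 opens it to amide acid 8. A second equivalent of DCC at 0 °C cyclises 8 through the amide oxygen, the kinetic course of carbodiimide dehydration of amic acids, to (3S,4S)-3,4-dimethyl-5-(quinolin-8-ylimino)dihydrofuran-2(3H)-one F6. This isoimide is an anhydride-like acylating agent, and its aminolysis by 6 (CH2Cl2, rt) should open the ring to 9.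

3. Step 5 (Boc activation). Boc transfer to two hindered anilide nitrogens may stay incomplete, or the still free N–H of the half-activated diamide may attack the neighbouring acyl carbamate and end in the N-quinolinyl succinimide. The fallback sets out from 12 and returns at 15, and replaces activation by hydrolysis. Heating 12 in 6 M HCl/dioxane at 100 °C should cleave both anilides, the second helped by the neighbouring carboxyl group, to (2S,3S)-2,3-bis(3,4-dimethoxybenzyl)succinic acid F7. Aryl methyl ethers are expected to withstand these conditions, and acid-catalysed enolisation is slow. LiAlH4 in THF (0 °C → reflux) then reduces F7 to diol 15.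

**Further compounds**

F1 | step 4 | (R)-3-acryloyl-4-benzyloxazolidin-2-one | C=CC(=O)N1[C@H](Cc2ccccc2)COC1=O
F2 | step 4 | (R,E)-4-benzyl-3-[3-(3,4-dimethoxyphenyl)acryloyl]oxazolidin-2-one | COc1ccc(/C=C/C(=O)N2[C@H](Cc3ccccc3)COC2=O)cc1OC
F3 | step 4 | (R)-4-benzyl-3-[3-(3,4-dimethoxyphenyl)propanoyl]oxazolidin-2-one | COc1ccc(CCC(=O)N2[C@H](Cc3ccccc3)COC2=O)cc1OC
F4 | step 4 | lithium (Z)-1-[(R)-4-benzyl-2-oxooxazolidin-3-yl]-3-(3,4-dimethoxyphenyl)prop-1-en-1-olate | COc1ccc(C/C=C(\O[Li])N2[C@H](Cc3ccccc3)COC2=O)cc1OC
F5 | step 4 | (2S,3S)-1,4-bis[(R)-4-benzyl-2-oxooxazolidin-3-yl]-2,3-bis(3,4-dimethoxybenzyl)butane-1,4-dione | O=C([C@@H](Cc1ccc(OC)c(OC)c1)[C@H](Cc1ccc(OC)c(OC)c1)C(=O)N1[C@H](Cc2ccccc2)COC1=O)N1[C@H](Cc2ccccc2)COC1=O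
F6 | step 3 | (3S,4S)-3,4-dimethyl-5-(quinolin-8-ylimino)dihydrofuran-2(3H)-one | O=C1[C@@H](C)[C@H](C)C(=Nc2cccc3cccnc23)O1
F7 | step 5 | (2S,3S)-2,3-bis(3,4-dimethoxybenzyl)succinic acid | OC(=O)[C@@H](Cc1ccc(OC)c(OC)c1)[C@H](Cc1ccc(OC)c(OC)c1)C(=O)O
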